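## Retrosynthetic overview
Numbering below is the iridoid one (C1 acetal, C3=C4 enol ether, C5/C9 ring fusion, C8 spiro carbon; Ca is the lactone CH–O and Cb the α-carbon).
1. The E-arylidene comes from aldol condensation of the α-CH2 lactone with 4-acetoxybenzaldehyde. That lactone is made last-but-one by oxa-Michael closure of a C1 lactol onto a spiro-butenolide, which forms the THF ring and sets Ca.
2. The dihydropyran lactol comes from acid unmasking of a C9 dimethyl acetal, captured by the enol of a C5-bound formylacetate. That C5–C4 bond comes from retentive Pd-catalysed allylic alkylation of a cyclopentenol.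
3. The spiro-butenolide comes from a Z-olefination/lactonisation of a tertiary α-hydroxy aldehyde.
4. The cyclopentene, with the C8 quaternary carbinol and the C9 substituent, comes from a dearomative oxa-Piancatelli ring contraction of a furylcarbinol made from furfuryl alcohol and dimethoxyacetaldehyde. The ring order is cyclopentene, butenolide, dihydropyran, THF, arylidene.

Compounds are numbered in order of appearance in the steps below.

Assumptions (one line): the furfuryl alkoxide lithiates at C5; the α-acetal carbinol still ionises under the mild acid; the C4 side-chain carbon of 11 is left unspecified because it is an epimerisable enol/keto mixture; the chiral acid is chosen to give the (4S,5S) enantiomer of 4.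

## Route

**Step 1**
Reactants: 1 furfuryl alcohol; 2 2,2-dimethoxyacetaldehyde (freshly dehydrated)
Product: 3 1-[5-(hydroxymethyl)furan-2-yl]-2,2-dimethoxyethan-1-ol (racemic at the carbinol)
Conditions: n-BuLi (2.2 equiv), THF, –78 → 0 °C; then 2, –78 °C → rt
Reagents that add atoms: none
Why: the alkoxide/C5-lithio dianion adds 1,2 to the aldehyde (organolithium addition); the carbinol stereocentre is erased in Step 2, so it is irrelevant.

**Step 2 (key step)**
Reactants: 3
Product: 4 (4S,5S)-5-(dimethoxymethyl)-4-hydroxy-4-(hydroxymethyl)cyclopent-2-en-1-one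
Conditions: chiral N-triflyl phosphoramide (10 mol%), MeCN, H2O (1.5 equiv), 40–60 °C
Reagents that add atoms: none (net isomerisation; water is consumed and regenerated)
Why: Proposed new method: enantioselective oxa-Piancatelli ring contraction. The secondary furfuryl alcohol ionises (the primary CH2OH does not). Water adds at the CH2OH-bearing furan C5, ring opening gives a 4-oxy-pentadienyl cation, and the chiral acid/counter-anion biases the sense of conrotatory 4π closure, with the donor OH rotating outward. This sets C8 (quaternary, tertiary OH) and C9 together, OH trans to the C9 acetal, so CH2OH (the future Ca) is cis to C1. The closest known reactions are the Piancatelli/aza-Piancatelli rearrangement and catalytic asymmetric Nazarov torquoselectivity.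

**Step 3**
Reactants: 4
Product: 5 (1S,4S,5S)-5-(dimethoxymethyl)-4-(hydroxymethyl)cyclopent-2-ene-1,4-diol
Conditions: NaBH4, CeCl3·7H2O, MeOH, –78 °C
Reagents that add atoms: none
Why: Luche 1,2-reduction; hydride enters anti to the adjacent C9 acetal, so C5–OH ends up cis to C1 and Ca on the same (α) face, which sets C5 for the later retentive substitution.

**Step 4**
Reactants: 5
Product: 6 (1S,4S,5S)-5-(dimethoxymethyl)-1,4-dihydroxycyclopent-2-ene-1-carbaldehyde
Conditions: TEMPO (10 mol%), PhI(OAc)2 (1.1 equiv), NaHCO3, CH2Cl2, 0 °C
Reagents that add atoms: none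
Why: TEMPO/BAIB oxidation is selective for the primary alcohol, giving the non-enolisable α-hydroxy aldehyde with no epimerisation, because C8 is quaternary.

**Step 5**
Reactants: 6; 7 methyl P,P-bis(2,2,2-trifluoroethyl)phosphonoacetate
Product: 8 (5R,6S,7S)-6-(dimethoxymethyl)-7-hydroxy-1-oxaspiro[4.4]nona-3,8-dien-2-one
Conditions: KHMDS (3.3 equiv), 18-crown-6, THF, –78 °C → rt
Reagents that add atoms: none (7 is the reactant that supplies Cb and Cc)
Why: Still–Gennari Z-selective Horner–Wadsworth–Emmons olefination gives the Z-γ-hydroxy enoate, which lactonises onto the tertiary C8 alkoxide to form the spiro-butenolide with C8 retained.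

**Step 6**
Reactants: 8
Product: 9 (5R,6S,7S)-6-(dimethoxymethyl)-2-oxo-1-oxaspiro[4.4]nona-3,8-dien-7-yl methyl carbonate
Conditions: ClCO2Me, pyridine, DMAP, CH2Cl2, 0 °C
Reagents that add atoms: methyl chloroformate, ClC(=O)OC
Why: O-acylation of the only free (α-face) allylic alcohol makes a Pd leaving group without disturbing C5.

**Step 7**
Reactants: 9; 10 sodium methyl 3-oxopropanoate (sodium formylacetate enolate)
Product: 11 methyl 2-[(5R,6S,7S)-6-(dimethoxymethyl)-2-oxo-1-oxaspiro[4.4]nona-3,8-dien-7-yl]-3-oxopropanoate (enol/keto mixture)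
Conditions: Pd2(dba)3·CHCl3 (2.5 mol%), PPh3 (20 mol%), THF, 50 °C
Reagents that add atoms: none (10 is the reactant)
Why: Tsuji–Trost allylic alkylation goes with net retention (ionisation anti, soft-nucleophile attack anti), so C4 is installed on the α face cis to C1 and Ca. Attack at C5 is favoured over the C7 terminus, which is neopentylic.

**Step 8**
Reactants: 11
Product: 12 methyl (4aS,7R,7aS)-1-hydroxy-5'-oxo-4a,7a-dihydro-1H,5'H-spiro[cyclopenta[c]pyran-7,2'-furan]-4-carboxylate (C1 lactol, anomeric mixture)
Conditions: TFA, THF/H2O (4:1), rt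
Reagents that add atoms: water, O
Why: acetal hydrolysis gives the C1 oxocarbenium or aldehyde, which is captured by the formylacetate enol oxygen (6-ring hemiacetalisation). The new ring is cis-fused because C4 and C1 are both α, and the anomeric C1 equilibrates.

**Step 9**
Reactants: 12
Product: 13 methyl tetracyclic acetal lactone, the target skeleton with α-CH2 (SMILES below)
Conditions: DBU (10 mol%), CH2Cl2, rt
Reagents that add atoms: none
Why: intramolecular 5-exo oxa-Michael addition of the lactol OH to the butenolide β-carbon (Ca) closes the THF ring. Only the cis-fused lactone/THF arrangement is geometrically possible, so Ca (and the C1 acetal centre) is fixed by ring constraint.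

**Step 10**
Reactants: 13; 14 4-acetoxybenzaldehyde
Product: 15 3-O-acetylprismatomerin (target)
Conditions: LiHMDS (1.05 equiv), THF, –78 °C; then 14, –78 °C; then Ac2O, DMAP, –78 → 0 °C; then DBU, CH2Cl2, 0 °C → rt
Reagents that add atoms: acetic anhydride, CC(=O)OC(C)=O (it also re-acetylates the phenol if acyl transfer occurs)
Why: lactone aldol addition, then O-acetylation of the aldolate and E1cB elimination of AcOH. The thermodynamic E-arylidene results, with Ar trans to C=O and cis to Ca as in the target; the acetate is a far better leaving group than the acetal oxygen, which avoids ring-opening.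

## Compound list
1 | furfuryl alcohol | OCc1ccco1 | starting material
2 | 2,2-dimethoxyacetaldehyde | COC(OC)C=O | starting material
3 | 1-[5-(hydroxymethyl)furan-2-yl]-2,2-dimethoxyethan-1-ol | OCc1ccc(o1)C(O)C(OC)OC | intermediate
4 | (4S,5S)-5-(dimethoxymethyl)-4-hydroxy-4-(hydroxymethyl)cyclopent-2-en-1-one | O=C1C=C[C@@](O)(CO)[C@H]1C(OC)OC | intermediate
5 | (1S,4S,5S)-5-(dimethoxymethyl)-4-(hydroxymethyl)cyclopent-2-ene-1,4-diol | O[C@H]1C=C[C@@](O)(CO)[C@H]1C(OC)OC | intermediate
6 | (1S,4S,5S)-5-(dimethoxymethyl)-1,4-dihydroxycyclopent-2-ene-1-carbaldehyde | O[C@H]1C=C[C@@](O)(C=O)[C@H]1C(OC)OC | intermediate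
7 | methyl P,P-bis(2,2,2-trifluoroethyl)phosphonoacetate | FC(F)(F)COP(=O)(CC(=O)OC)OCC(F)(F)F | starting material
8 | (5R,6S,7S)-6-(dimethoxymethyl)-7-hydroxy-1-oxaspiro[4.4]nona-3,8-dien-2-one | O[C@H]1C=C[C@]2(OC(=O)C=C2)[C@H]1C(OC)OC | intermediate
9 | (5R,6S,7S)-6-(dimethoxymethyl)-2-oxo-1-oxaspiro[4.4]nona-3,8-dien-7-yl methyl carbonate | COC(=O)O[C@H]1C=C[C@]2(OC(=O)C=C2)[C@H]1C(OC)OC | intermediate
10 | sodium methyl 3-oxopropanoate (formylacetate enolate) | COC(=O)/C=C\[O-].[Na+] | starting material
11 | methyl 2-[(5R,6S,7S)-6-(dimethoxymethyl)-2-oxo-1-oxaspiro[4.4]nona-3,8-dien-7-yl]-3-oxopropanoate | O=CC(C(=O)OC)[C@H]1C=C[C@]2(OC(=O)C=C2)[C@H]1C(OC)OC | intermediate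
12 | spiro lactol (C1 epimeric mixture), methyl (4aS,7R,7aS)-1-hydroxy-5'-oxo-spiro[cyclopenta[c]pyran-7,2'-furan]-4-carboxylate | COC(=O)C1=COC(O)[C@H]2[C@@H]1C=C[C@]23OC(=O)C=C3 | intermediate
13 | tetracyclic acetal lactone (target skeleton with α-CH2) | COC(=O)C1=CO[C@@H]2O[C@H]3CC(=O)O[C@]34C=C[C@H]1[C@H]24 | intermediate
14 | 4-acetoxybenzaldehyde | CC(=O)Oc1ccc(C=O)cc1 | starting material
15 | 3-O-acetylprismatomerin | COC(=O)C1=CO[C@@H]2O[C@H]3/C(=C\c4ccc(OC(C)=O)cc4)C(=O)O[C@]34C=C[C@H]1[C@H]24 | target

## Totals
Total steps: 10. Longest linear sequence: 10, from furfuryl alcohol.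

Three steps most likely to fail:
1. **Step 2 (asymmetric oxa-Piancatelli).** Risks are ee, competing ionisation of the primary CH2OH, acetal hydrolysis, and the OH/R trans outcome. Fallback: run it racemic with Dy(OTf)3 and resolve the primary-alcohol stage (4 or 5) by lipase acylation, or make the cyclopentene by Pd desymmetrisation of a meso cyclopentene-1,3-diol dicarbonate instead.
2. **Step 7 (C5–C4 Pd alkylation).** Risks are C5 versus C7 regiochemistry and attack on the hindered α face. Fallback: an intramolecular version, in which the C1 lactol is esterified with methyl malonyl chloride and cyclised by Pd(0) so that the tether delivers C4 to the α face, followed by lactone-to-enol-ether conversion.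
3. **Step 10 (aldol condensation).** The lactone enolate may undergo retro-oxa-Michael E1cB ring-opening. Fallback: run Step 9 in the presence of 14 as a tandem oxa-Michael/aldol so the enolate is trapped as it forms, then Ac2O/DBU.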